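**Plan**

- Numbering follows chroman-2-one: unprimed atoms for ring A (the 5,7-dioxygenated lactone), primed atoms for ring B (the 5',6',7',8'-tetraoxygenated lactone).
- Cuts: (i) the seven O–methyl bonds used as protection; (ii) ring B at C3'–C4' together with its acyl–O1' bond, giving a ring A ketene and a ring B quinone methide phenolate; (iii) ring A at C3–C4/O1–C2, giving an o-quinone methide and a four-carbon enal ester that supplies C2, C3, C3' and C2'.
- Forward order: ring A lactone by a carbene-catalysed [4+2] annulation, side-chain acid to ketene, closure of ring B onto it, global demethylation.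
- Enabling feature: C4' is a diarylmethine para to the oxygen of its 4-hydroxyphenyl group and ortho to the lactone oxygen O1' (a latent p-quinone methide); C3' is α to the ring B carbonyl C2' (a latent ester enolate); the O1'–C2' ester tethers them for a six-membered closure.
- Stereochemistry: C3/C4 (cis) come from the chiral triazolium catalyst. C4' forms from a planar quinone methide, so the racemic precursor converges. C3'/C4' are set in the ring closure by enolate geometry and by C3. Both cis lactones are kinetic and are kept by avoiding strong base afterwards.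

Key step: step 8

Assumption: the facial sense of the triazolium salt in step 3 is taken from the usual enolate oxa-Diels–Alder model; both enantiomers of the salt are commercial, so the antipode is used if the model errs.

**Step 1**
Reactants: 1 2-hydroxy-4,6-dimethoxybenzaldehyde; 2 4-methoxyphenylmagnesium bromide
Product: 3 rac-2-[hydroxy(4-methoxyphenyl)methyl]-3,5-dimethoxyphenol
Conditions: 4-MeOC6H4MgBr (2.2 equiv), THF, 0 °C → rt; aq. NH4Cl
Reagents that add atoms: none
Why: Grignard addition to the aldehyde, after the first equivalent deprotonates the phenol, should give the diarylmethanol, whose racemic stereocenter is erased in step 3.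

**Step 2**
Reactants: 3 rac-2-[hydroxy(4-methoxyphenyl)methyl]-3,5-dimethoxyphenol
Product: 4 rac-3,5-dimethoxy-2-[(4-methoxyphenyl)(4-methylbenzenesulfonyl)methyl]phenol
Conditions: 4-MeC6H4SO2Na, HCO2H, H2O, rt
Reagents that add atoms: sodium 4-methylbenzenesulfinate, Cc1ccc(S(=O)[O-])cc1.[Na+]
Why: Acid ionizes the doubly activated benzhydrol to a quinone-methide-type cation that sulfinate captures at sulfur (SN1 substitution), giving a bench-stable racemic quinone methide precursor.

**Step 3**
Reactants: 4 rac-3,5-dimethoxy-2-[(4-methoxyphenyl)(4-methylbenzenesulfonyl)methyl]phenol; 5 tert-butyl (2E)-4-oxobut-2-enoate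
Product: 7 tert-butyl 2-[(3R,4R)-5,7-dimethoxy-4-(4-methoxyphenyl)-2-oxo-3,4-dihydro-2H-chromen-3-yl]acetate, via o-quinone methide 6 (not isolated)
Conditions: (5aS,10bR)-5a,10b-dihydro-2-(2,4,6-trimethylphenyl)-4H,6H-indeno[2,1-b][1,2,4]triazolo[4,3-d][1,4]oxazinium chloride (10 mol %), Cs2CO3 (1.2 equiv), CH2Cl2, 0 °C → rt
Reagents that add atoms: none
Why: Base-induced 1,4-elimination of sulfinate gives planar (E)-o-quinone methide 6 (both enantiomers of 4 converge) while the carbene turns enal 5, by β-protonation of its ester-stabilized acyl anion equivalent, into an azolium enolate, and their endo oxa-Diels–Alder reaction (carbene-catalysed enolate [4+2] annulation) should give the cis lactone with C3 and C4 both R through shielding of one enolate face by the chiral triazolium.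

**Step 4**
Reactants: 7 tert-butyl 2-[(3R,4R)-5,7-dimethoxy-4-(4-methoxyphenyl)-2-oxo-3,4-dihydro-2H-chromen-3-yl]acetate
Product: 8 2-[(3R,4R)-5,7-dimethoxy-4-(4-methoxyphenyl)-2-oxo-3,4-dihydro-2H-chromen-3-yl]acetic acid
Conditions: CF3CO2H, CH2Cl2, 0 °C → rt
Reagents that add atoms: none
Why: Acidolysis of the tert-butyl ester (E1 loss of isobutene) leaves the aryl lactone, the methyl ethers and the base-sensitive cis C3 center untouched.

**Step 5**
Reactants: 8 2-[(3R,4R)-5,7-dimethoxy-4-(4-methoxyphenyl)-2-oxo-3,4-dihydro-2H-chromen-3-yl]acetic acid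
Product: 9 2-[(3R,4R)-5,7-dimethoxy-4-(4-methoxyphenyl)-2-oxo-3,4-dihydro-2H-chromen-3-yl]acetyl chloride
Conditions: (COCl)2, DMF (cat.), CH2Cl2, 0 °C → rt; evaporate, use crude
Reagents that add atoms: oxalyl chloride, ClC(=O)C(=O)Cl
Why: Acid chloride formation through the DMF-derived chloroiminium catalyst is non-basic and should not epimerize C3.

**Step 6**
Reactants: 10 1,2,3,4-tetramethoxybenzene
Product: 13 2,3,4,5-tetramethoxyphenol, via aryllithium 11 (not isolated), via arylboronate 12 (not isolated)
Conditions: n-BuLi, TMEDA, THF, 0 °C; B(OMe)3, −78 °C → rt; H2O2, AcOH, 0 °C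
Reagents that add atoms: hydrogen peroxide, OO
Why: Methoxy-directed ortho-lithiation can only occur at the one type of free ring position, and borylation followed by oxidative 1,2-migration of the aryl group from boron to oxygen converts the C–Li bond into the phenol.

**Step 7**
Reactants: 13 2,3,4,5-tetramethoxyphenol; 14 4-hydroxybenzaldehyde
Product: 16 rac-2-[(4-hydroxyphenyl)(4-methylbenzenesulfonyl)methyl]-3,4,5,6-tetramethoxyphenol, via carbinol 15 (not isolated)
Conditions: 4-MeC6H4SO2Na, HCO2H, H2O, 40 °C
Reagents that add atoms: sodium 4-methylbenzenesulfinate, Cc1ccc(S(=O)[O-])cc1.[Na+]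
Why: The single free position of 13 is ortho to its hydroxyl group, so acid-mediated hydroxyalkylation (Friedel–Crafts type) can only give carbinol 15, which ionizes to the quinone methide cation and is trapped by sulfinate as the racemic sulfone.

**Step 8**
Reactants: 9 2-[(3R,4R)-5,7-dimethoxy-4-(4-methoxyphenyl)-2-oxo-3,4-dihydro-2H-chromen-3-yl]acetyl chloride; 16 rac-2-[(4-hydroxyphenyl)(4-methylbenzenesulfonyl)methyl]-3,4,5,6-tetramethoxyphenol
Product: 20 (3S,3'S,4R,4'R)-4'-(4-hydroxyphenyl)-5,5',6',7,7',8'-hexamethoxy-4-(4-methoxyphenyl)-3,3',4,4'-tetrahydro-2H,2'H-[3,3'-bichromene]-2,2'-dione, via ketene 17 (not isolated), via quinone methide phenolate 18 (not isolated), via ester enolate 19 (not isolated)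
Conditions: 16 + LiN(SiMe3)2 (2.0 equiv), THF, −78 → 0 °C; separately 9 + iPr2NEt, THF, −78 °C; add the ketene solution at −78 °C, warm to −20 °C; aq. NH4Cl
Reagents that add atoms: none
Why: Proposed new method: iPr2NEt converts acid chloride 9 into ketene 17 and LiN(SiMe3)2 converts sulfone 16, by loss of sulfinate, into quinone methide phenolate 18; the ring B oxygen O1' adds in the ketene plane anti to C3 to give ester enolate 19 with its oxido group cis to C3, and C3' then closes ring B on the exocyclic carbon C4' of the p-quinone methide (6-(enolendo)-exo-trig 1,6-addition) with aromatization to the 4-hydroxyphenyl group. The closest known reaction types are the Lewis-base-catalysed formal [4+2] annulations of o-hydroxyphenyl p-quinone methides with ammonium or azolium enolates to 4-aryl-3,4-dihydrocoumarins and the addition of phenolates to ketenes; new are the order of events (O-acylation first, then C–C ring closure, no nucleophilic catalyst) and a quinone methide without stabilizing tert-butyl groups. C4' arises from a planar quinone methide, so both enantiomers of 16 converge, and its aryl group is forced pseudo-axial by the peri 5'-methoxy group, while the C3' substituent trans to O1' in 19 becomes pseudo-equatorial, which should make ring B cis. The absolute sense at C3' is expected to follow from C3: with lithium bridging the enolate oxygen and the ring A lactone carbonyl (C2 inside), H3 faces the incoming quinone methide and C4 with its axial aryl is anti, which leads to 3'S,4'R. The step needs O-acylation at the hindered ring B oxygen and not at the quinoid oxygen; both ester enolates can revert to 17 and 18 by E1cB loss of the stabilized aryloxide, but only the ring B ester can cyclize, so the mixture should funnel to 20. No base stronger than an aryloxide is present when the fragments meet, so the epimerizable cis C3–H of ring A should stay untouched.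

**Step 9**
Reactants: 20 (3S,3'S,4R,4'R)-4'-(4-hydroxyphenyl)-5,5',6',7,7',8'-hexamethoxy-4-(4-methoxyphenyl)-3,3',4,4'-tetrahydro-2H,2'H-[3,3'-bichromene]-2,2'-dione
Product: 21 (3S,3'S,4R,4'R)-5,5',6',7,7',8'-hexahydroxy-4,4'-bis(4-hydroxyphenyl)-3,3',4,4'-tetrahydro-2H,2'H-[3,3'-bichromene]-2,2'-dione
Conditions: BBr3 (excess), CH2Cl2, −78 → 0 °C; degassed H2O, argon
Reagents that add atoms: none
Why: BBr3 cleaves all seven aryl methyl ethers by bromide attack on the boron-complexed methyl groups, an acidic Lewis-acid ether cleavage that should leave the two aryl lactones and the four stereocenters unchanged.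

**Compound list**

1 | 2-hydroxy-4,6-dimethoxybenzaldehyde | COc1cc(O)c(C=O)c(OC)c1 | starting material
2 | 4-methoxyphenylmagnesium bromide | COc1ccc([Mg]Br)cc1 | starting material
3 | rac-2-[hydroxy(4-methoxyphenyl)methyl]-3,5-dimethoxyphenol | COc1ccc(C(O)c2c(O)cc(OC)cc2OC)cc1 | intermediate
4 | rac-3,5-dimethoxy-2-[(4-methoxyphenyl)(4-methylbenzenesulfonyl)methyl]phenol | COc1ccc(C(c2c(O)cc(OC)cc2OC)S(=O)(=O)c2ccc(C)cc2)cc1 | intermediate
5 | tert-butyl (2E)-4-oxobut-2-enoate | CC(C)(C)OC(=O)/C=C/C=O | starting material
6 | (6E)-3,5-dimethoxy-6-[(4-methoxyphenyl)methylidene]cyclohexa-2,4-dien-1-one | COc1ccc(/C=C2\C(OC)=CC(OC)=CC2=O)cc1 | intermediate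
7 | tert-butyl 2-[(3R,4R)-5,7-dimethoxy-4-(4-methoxyphenyl)-2-oxo-3,4-dihydro-2H-chromen-3-yl]acetate | O=C1Oc2cc(OC)cc(OC)c2[C@@H](c2ccc(OC)cc2)[C@H]1CC(=O)OC(C)(C)C | intermediate
8 | 2-[(3R,4R)-5,7-dimethoxy-4-(4-methoxyphenyl)-2-oxo-3,4-dihydro-2H-chromen-3-yl]acetic acid | O=C1Oc2cc(OC)cc(OC)c2[C@@H](c2ccc(OC)cc2)[C@H]1CC(=O)O | intermediate
9 | 2-[(3R,4R)-5,7-dimethoxy-4-(4-methoxyphenyl)-2-oxo-3,4-dihydro-2H-chromen-3-yl]acetyl chloride | O=C1Oc2cc(OC)cc(OC)c2[C@@H](c2ccc(OC)cc2)[C@H]1CC(=O)Cl | intermediate
10 | 1,2,3,4-tetramethoxybenzene | COc1ccc(OC)c(OC)c1OC | starting material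
11 | (2,3,4,5-tetramethoxyphenyl)lithium | [Li]c1cc(OC)c(OC)c(OC)c1OC | intermediate
12 | dimethyl (2,3,4,5-tetramethoxyphenyl)boronate | COB(OC)c1cc(OC)c(OC)c(OC)c1OC | intermediate
13 | 2,3,4,5-tetramethoxyphenol | COc1cc(O)c(OC)c(OC)c1OC | intermediate
14 | 4-hydroxybenzaldehyde | O=Cc1ccc(O)cc1 | starting material
15 | rac-2-[hydroxy(4-hydroxyphenyl)methyl]-3,4,5,6-tetramethoxyphenol | COc1c(O)c(C(O)c2ccc(O)cc2)c(OC)c(OC)c1OC | intermediate
16 | rac-2-[(4-hydroxyphenyl)(4-methylbenzenesulfonyl)methyl]-3,4,5,6-tetramethoxyphenol | COc1c(O)c(C(c2ccc(O)cc2)S(=O)(=O)c2ccc(C)cc2)c(OC)c(OC)c1OC | intermediate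
17 | (3S,4R)-5,7-dimethoxy-4-(4-methoxyphenyl)-3-(2-oxoethenyl)-3,4-dihydro-2H-chromen-2-one | O=C1Oc2cc(OC)cc(OC)c2[C@@H](c2ccc(OC)cc2)[C@H]1C=C=O | intermediate
18 | lithium 2,3,4,5-tetramethoxy-6-[(4-oxocyclohexa-2,5-dien-1-ylidene)methyl]phenolate | [Li+].[O-]c1c(OC)c(OC)c(OC)c(OC)c1C=C1C=CC(=O)C=C1 | intermediate
19 | lithium (1E)-2-[(3S,4R)-5,7-dimethoxy-4-(4-methoxyphenyl)-2-oxo-3,4-dihydro-2H-chromen-3-yl]-1-{2,3,4,5-tetramethoxy-6-[(4-oxocyclohexa-2,5-dien-1-ylidene)methyl]phenoxy}ethen-1-olate (oxido group cis to C3) | [Li+].O=C1Oc2cc(OC)cc(OC)c2[C@@H](c2ccc(OC)cc2)[C@H]1/C=C(\[O-])Oc1c(OC)c(OC)c(OC)c(OC)c1C=C1C=CC(=O)C=C1 | intermediate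
20 | (3S,3'S,4R,4'R)-4'-(4-hydroxyphenyl)-5,5',6',7,7',8'-hexamethoxy-4-(4-methoxyphenyl)-3,3',4,4'-tetrahydro-2H,2'H-[3,3'-bichromene]-2,2'-dione | O=C1Oc2cc(OC)cc(OC)c2[C@@H](c2ccc(OC)cc2)[C@H]1[C@H]1C(=O)Oc2c(OC)c(OC)c(OC)c(OC)c2[C@H]1c1ccc(O)cc1 | intermediate
21 | (3S,3'S,4R,4'R)-5,5',6',7,7',8'-hexahydroxy-4,4'-bis(4-hydroxyphenyl)-3,3',4,4'-tetrahydro-2H,2'H-[3,3'-bichromene]-2,2'-dione | O=C1Oc2cc(O)cc(O)c2[C@@H](c2ccc(O)cc2)[C@H]1[C@H]1C(=O)Oc2c(O)c(O)c(O)c(O)c2[C@H]1c1ccc(O)cc1 | target

**Step count and risks**

Total steps: 9. Longest linear sequence: 7 (steps 1, 2, 3, 4, 5, 8, 9).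

1. Step 8 (Proposed new method). What may go wrong: poor facial selectivity at C3' if the lithium bridge to the ring A carbonyl does not organize the ring closure; acylation of the product phenolate by ketene; ketene dimerization. The fallback uses known chemistry and sets out from acid 8. DCC and 4-nitrophenol would give the activated ester 4-nitrophenyl 2-[(3R,4R)-5,7-dimethoxy-4-(4-methoxyphenyl)-2-oxo-3,4-dihydro-2H-chromen-3-yl]acetate F1. With sulfone 16, Cs2CO3 and the triazolium salt of step 3, the carbene would displace 4-nitrophenolate from F1 and the resulting acyl azolium would be deprotonated to an azolium enolate. That enolate would undergo the established catalyst-controlled formal [4+2] annulation with the o-hydroxyphenyl p-quinone methide released from 16. Because both halves of the target have the same sense, the same catalyst enantiomer as in step 3 should set C3' and C4'. The fallback comes back to the route at 20.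

2. Step 3. What may go wrong: bond formation through the homoenolate carbon instead of the enolate (a [4+3] annulation), or base-induced loss of the cis configuration at C3. The fallback sets out from sulfone 4 and changes how the enolate is made. Commercial tert-butyl 4-oxobutanoate would be used under oxidative carbene catalysis (same triazolium salt, 3,3',5,5'-tetra-tert-butyldiphenoquinone as oxidant, Cs2CO3). The saturated aldehyde is oxidized on the catalyst to the acyl azolium and deprotonated to the same azolium enolate, so no homoenolate can form. The [4+2] annulation with 6 comes back to the route at 7.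

3. Step 7. What may go wrong: capture of the benzylic cation by a second molecule of phenol (over-arylation to a triarylmethane), and slow hydroxyalkylation by the electron-rich aldehyde. The fallback sets out from phenol 13 and builds the carbinol stepwise. Ortho-formylation (MgCl2, Et3N, paraformaldehyde) would give 2-hydroxy-3,4,5,6-tetramethoxybenzaldehyde F2. Addition of 4-(tetrahydropyran-2-yloxy)phenylmagnesium bromide would give 2-{hydroxy[4-(tetrahydropyran-2-yloxy)phenyl]methyl}-3,4,5,6-tetramethoxyphenol F3. Sodium 4-methylbenzenesulfinate in aqueous formic acid would then remove the acetal and install the sulfone, coming back to the route at 16.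

**Further compounds**

F1 | step 8 | 4-nitrophenyl 2-[(3R,4R)-5,7-dimethoxy-4-(4-methoxyphenyl)-2-oxo-3,4-dihydro-2H-chromen-3-yl]acetate | O=C1Oc2cc(OC)cc(OC)c2[C@@H](c2ccc(OC)cc2)[C@H]1CC(=O)Oc1ccc([N+](=O)[O-])cc1
F0 | step 3 | none | none
F2 | step 7 | 2-hydroxy-3,4,5,6-tetramethoxybenzaldehyde | COc1c(O)c(C=O)c(OC)c(OC)c1OC
F3 | step 7 | 2-{hydroxy[4-(tetrahydropyran-2-yloxy)phenyl]methyl}-3,4,5,6-tetramethoxyphenol | COc1c(O)c(C(O)c2ccc(OC3CCCCO3)cc2)c(OC)c(OC)c1OC
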